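**Retrosynthetic overview**
1. Ring C is made last: a one-carbon ring expansion (radical 1,2-acyl shift) turns a 2-aryl-2-(iodomethyl)benzofuran-3(2H)-one into the flavanone, a chiral thiol sets the C2–H bond as 2S, and MOM removal then gives the target.
2. The quaternary benzofuranone comes from a 7-prenyl-4,6-bis(MOM)benzofuran-3(2H)-one, a 6-bromo-8-prenyl-2,2-dimethylchromene and CH2I2 (Pd α-arylation, then enolate alkylation).
3. Ring A piece: resorcinol → bis-MOM ether → C–H borylation/oxidation (third oxygen) → ortho-prenylation → O-alkylation → intramolecular acylation, which closes the furanone ring with the prenyl group fixed next to the ring oxygen.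
4. Ring B piece: 4-bromophenol → ortho-prenylation → chromene annulation with 3-methylbut-2-enal (pyran ring).
5. Ring order: furanone ring on ring A (step 5), pyran ring on ring B (step 7), union (step 8), five- to six-membered expansion to ring C (step 9).

Assumption: the face selectivity of the chiral thiol in step 9 must be fixed by experiment; the peptide enantiomer that gives the 2S product is used (both mirror-image peptides are accessible).

**Step 1**
Reactants: 1 resorcinol
Product: 2 1,3-bis(methoxymethoxy)benzene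
Conditions: NaH, MOMCl, DMF, 0 °C → rt
Reagents that add atoms: chloromethyl methyl ether COCCl
Why: Williamson-type O-alkylation of both phenoxides gives the bis-acetal, a standard MOM protection.

**Step 2**
Reactants: 2 1,3-bis(methoxymethoxy)benzene
Product: 4 3,5-bis(methoxymethoxy)phenol, via arylboronate 3 (not isolated)
Conditions: [Ir(OMe)(cod)]2 (1.5 mol%), dtbpy (3 mol%), B2pin2, THF, 80 °C; then 30% H2O2, aq. NaOH, 0 °C → rt
Reagents that add atoms: bis(pinacolato)diboron CC1(C)OB(OC1(C)C)B1OC(C)(C)C(C)(C)O1 (boron and pinacolate of intermediate 3 only); hydrogen peroxide OO (phenol oxygen of 4)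
Why: Sterically controlled iridium-catalysed C–H borylation goes to C5, the only C–H without an ortho substituent, and the C–B bond is then oxidised to the phenol (borylation–oxidation).

**Step 3**
Reactants: 4 3,5-bis(methoxymethoxy)phenol; 5 1-bromo-3-methylbut-2-ene (prenyl bromide)
Product: 6 3,5-bis(methoxymethoxy)-2-(3-methylbut-2-en-1-yl)phenol
Conditions: NaH, toluene, 0 °C → rt
Reagents that add atoms: none
Why: ortho-Selective C-alkylation of the sodium phenoxide as a tight ion pair in a non-polar solvent; the two ortho positions are equivalent, so one C-prenyl isomer forms next to the free OH.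

**Step 4**
Reactants: 6 3,5-bis(methoxymethoxy)-2-(3-methylbut-2-en-1-yl)phenol; 7 2-chloro-N,N-dimethylacetamide
Product: 8 2-[3,5-bis(methoxymethoxy)-2-(3-methylbut-2-en-1-yl)phenoxy]-N,N-dimethylacetamide
Conditions: K2CO3, NaI (cat.), DMF, 60 °C
Reagents that add atoms: none
Why: Williamson ether synthesis on the only free phenol, which becomes the ring oxygen flanked by the prenyl group.

**Step 5**
Reactants: 8 2-[3,5-bis(methoxymethoxy)-2-(3-methylbut-2-en-1-yl)phenoxy]-N,N-dimethylacetamide
Product: 10 4,6-bis(methoxymethoxy)-7-(3-methylbut-2-en-1-yl)benzofuran-3(2H)-one, via iminium triflate 9 (not isolated)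
Conditions: Tf2O (1.1 equiv), 2-chloropyridine (1.5 equiv), CH2Cl2 (0.02 M), −78 → 0 °C; then aq. NaOAc/AcOH (pH 5), rt
Reagents that add atoms: trifluoromethanesulfonic anhydride O=S(=O)(OS(=O)(=O)C(F)(F)F)C(F)(F)F (triflate counter-ion of intermediate 9 only); water O (carbonyl oxygen of 10)
Why: Electrophilic amide activation followed by intramolecular Friedel–Crafts (Vilsmeier–Haack-type) acylation at the only free position ortho to the ether oxygen, then iminium hydrolysis, so the prenyl group ends up at C7 beside the ring oxygen.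

**Step 6**
Reactants: 11 4-bromophenol; 5 1-bromo-3-methylbut-2-ene (prenyl bromide)
Product: 12 4-bromo-2-(3-methylbut-2-en-1-yl)phenol
Conditions: NaH, toluene, 0 °C → rt
Reagents that add atoms: none
Why: ortho-Selective C-alkylation of the sodium phenoxide in a non-polar solvent, with the para position blocked by bromine.

**Step 7**
Reactants: 12 4-bromo-2-(3-methylbut-2-en-1-yl)phenol; 13 3-methylbut-2-enal
Product: 14 6-bromo-2,2-dimethyl-8-(3-methylbut-2-en-1-yl)-2H-chromene
Conditions: PhB(OH)2, AcOH, toluene, reflux (Dean–Stark)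
Reagents that add atoms: none
Why: Boronic-acid-templated ortho-condensation of the phenol with the enal gives an ortho-quinone methide that closes by oxa-6π electrocyclisation at the one free ortho position (chromene annulation).

**Step 8**
Reactants: 10 4,6-bis(methoxymethoxy)-7-(3-methylbut-2-en-1-yl)benzofuran-3(2H)-one; 14 6-bromo-2,2-dimethyl-8-(3-methylbut-2-en-1-yl)-2H-chromene; 15 diiodomethane
Product: 17 rac-2-[2,2-dimethyl-8-(3-methylbut-2-en-1-yl)-2H-chromen-6-yl]-2-(iodomethyl)-4,6-bis(methoxymethoxy)-7-(3-methylbut-2-en-1-yl)benzofuran-3(2H)-one, via sodium enolate 16 (not isolated)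
Conditions: Pd2(dba)3 (2 mol%), XPhos (8 mol%), NaOtBu (2.3 equiv), toluene, 70 °C; then CH2I2 (6 equiv), DMF, 45 °C
Reagents that add atoms: sodium tert-butoxide CC(C)(C)[O-].[Na+] (sodium of intermediate 16 only)
Why: Buchwald–Hartwig-type palladium-catalysed ketone α-arylation, then C-alkylation of the air-sensitive tertiary enolate in the same flask; the quaternary C2 is racemic, which is harmless because it becomes planar in step 9.

**Step 9**
Reactants: 17 rac-2-[2,2-dimethyl-8-(3-methylbut-2-en-1-yl)-2H-chromen-6-yl]-2-(iodomethyl)-4,6-bis(methoxymethoxy)-7-(3-methylbut-2-en-1-yl)benzofuran-3(2H)-one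
Product: 18 (2S)-2-[2,2-dimethyl-8-(3-methylbut-2-en-1-yl)-2H-chromen-6-yl]-5,7-bis(methoxymethoxy)-8-(3-methylbut-2-en-1-yl)chroman-4-one
Conditions: (Me3Si)3SiH (1.3 equiv, syringe pump, 6 h), peptide thiol Boc-Cys-Pro-Aib-Phe-NMe2 (5 mol%; Pro opposite in hand to Cys and Phe; the peptide enantiomer that gives 2S), Et3B (20 mol%)/air, PhCF3 (0.01 M), 0 °C
Reagents that add atoms: none
Why: Proposed new method: silyl-radical iodine abstraction from 17 gives a primary radical that adds 3-exo to the C3 carbonyl, and the cyclopropyloxy radical opens by β-scission of the old C2–C3 bond (radical 1,2-acyl shift, Dowd–Beckwith ring expansion) to the six-membered benzylic α-oxy C2 radical, whose planar centre erases the racemic C2 of 17; the chiral thiol then delivers H to one face to set 2S and is regenerated by the silane (polarity-reversal chain); the closest known chemistry is the tin-hydride Dowd–Beckwith expansion of halomethyl β-keto esters and thiol-catalysed enantioselective H-atom transfer in silane radical chains, neither shown on a 2-aryl benzofuranone nor combined in one step.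

**Step 10**
Reactants: 18 (2S)-2-[2,2-dimethyl-8-(3-methylbut-2-en-1-yl)-2H-chromen-6-yl]-5,7-bis(methoxymethoxy)-8-(3-methylbut-2-en-1-yl)chroman-4-one
Product: 19 Maackiaflavanone B
Conditions: 3 M aq. HCl, MeOH, 45 °C
Reagents that add atoms: none
Why: Acid-catalysed acetal exchange removes both MOM groups under conditions that leave the prenyl and chromene alkenes intact and do not open the flavanone, so C2 stays 2S.

**Compound list**
1 | resorcinol (benzene-1,3-diol) | Oc1cccc(O)c1 | starting material
2 | 1,3-bis(methoxymethoxy)benzene | COCOc1cccc(OCOC)c1 | intermediate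
3 | 2-[3,5-bis(methoxymethoxy)phenyl]-4,4,5,5-tetramethyl-1,3,2-dioxaborolane | COCOc1cc(OCOC)cc(c1)B1OC(C)(C)C(C)(C)O1 | intermediate
4 | 3,5-bis(methoxymethoxy)phenol | COCOc1cc(O)cc(OCOC)c1 | intermediate
5 | 1-bromo-3-methylbut-2-ene (prenyl bromide) | CC(C)=CCBr | starting material
6 | 3,5-bis(methoxymethoxy)-2-(3-methylbut-2-en-1-yl)phenol | Oc1cc(OCOC)cc(OCOC)c1CC=C(C)C | intermediate
7 | 2-chloro-N,N-dimethylacetamide | CN(C)C(=O)CCl | starting material
8 | 2-[3,5-bis(methoxymethoxy)-2-(3-methylbut-2-en-1-yl)phenoxy]-N,N-dimethylacetamide | CN(C)C(=O)COc1cc(OCOC)cc(OCOC)c1CC=C(C)C | intermediate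
9 | N-[4,6-bis(methoxymethoxy)-7-(3-methylbut-2-en-1-yl)benzofuran-3(2H)-ylidene]-N-methylmethanaminium triflate | C[N+](C)=C1COc2c(CC=C(C)C)c(OCOC)cc(OCOC)c12.[O-]S(=O)(=O)C(F)(F)F | intermediate
10 | 4,6-bis(methoxymethoxy)-7-(3-methylbut-2-en-1-yl)benzofuran-3(2H)-one | O=C1COc2c(CC=C(C)C)c(OCOC)cc(OCOC)c12 | intermediate
11 | 4-bromophenol | Oc1ccc(Br)cc1 | starting material
12 | 4-bromo-2-(3-methylbut-2-en-1-yl)phenol | Oc1ccc(Br)cc1CC=C(C)C | intermediate
13 | 3-methylbut-2-enal | CC(C)=CC=O | starting material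
14 | 6-bromo-2,2-dimethyl-8-(3-methylbut-2-en-1-yl)-2H-chromene | CC(C)=CCc1cc(Br)cc2C=CC(C)(C)Oc12 | intermediate
15 | diiodomethane | ICI | starting material
16 | sodium 2-[2,2-dimethyl-8-(3-methylbut-2-en-1-yl)-2H-chromen-6-yl]-4,6-bis(methoxymethoxy)-7-(3-methylbut-2-en-1-yl)benzofuran-3-olate | [Na+].[O-]c1c(-c2cc(CC=C(C)C)c3OC(C)(C)C=Cc3c2)oc2c(CC=C(C)C)c(OCOC)cc(OCOC)c12 | intermediate
17 | rac-2-[2,2-dimethyl-8-(3-methylbut-2-en-1-yl)-2H-chromen-6-yl]-2-(iodomethyl)-4,6-bis(methoxymethoxy)-7-(3-methylbut-2-en-1-yl)benzofuran-3(2H)-one | O=C1C(CI)(c2cc(CC=C(C)C)c3OC(C)(C)C=Cc3c2)Oc2c(CC=C(C)C)c(OCOC)cc(OCOC)c12 | intermediate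
18 | (2S)-2-[2,2-dimethyl-8-(3-methylbut-2-en-1-yl)-2H-chromen-6-yl]-5,7-bis(methoxymethoxy)-8-(3-methylbut-2-en-1-yl)chroman-4-one | CC(C)=CCc1cc([C@@H]2CC(=O)c3c(OCOC)cc(OCOC)c(CC=C(C)C)c3O2)cc2c1OC(C)(C)C=C2 | intermediate
19 | Maackiaflavanone B, (2S)-2-[2,2-dimethyl-8-(3-methylbut-2-en-1-yl)-2H-chromen-6-yl]-5,7-dihydroxy-8-(3-methylbut-2-en-1-yl)chroman-4-one | CC(C)=CCc1cc([C@@H]2CC(=O)c3c(O)cc(O)c(CC=C(C)C)c3O2)cc2c1OC(C)(C)C=C2 | target

**Totals**
Total step count: 10. Longest linear sequence: 8 steps (1, 2, 3, 4, 5, 8, 9, 10 from resorcinol); the ring B branch (steps 6 and 7) joins at step 8.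

**Steps most likely to fail, with fallbacks**

Step 9 (the proposed new step). The thiol or silane may reduce the primary radical before the acyl shift, which would give the 2-methyl ketone. The primary radical may also lose the aryloxyl group by β-scission, opening a path to isoflavanone-type by-products. The H-atom transfer may give low ee, or the thiyl radical may re-abstract the C2–H. The fallback uses known chemistry, sets out from 17 and comes back at 18. Slow addition of n-Bu3SnH/AIBN to 17 in refluxing benzene at high dilution (classical Dowd–Beckwith ring expansion) gives the racemic bis-MOM flavanone F1. Kinetic resolution by asymmetric transfer hydrogenation ([Cp*RhCl((R,R)-TsDPEN)], HCO2H/Et3N, EtOAc, rt, about 55% conversion) reduces the 2R enantiomer to the (2R,4R)-cis-flavan-4-ol F2 and leaves 18, which is separated by chromatography. If the sense of the resolution is reversed, the mirror-image catalyst is used.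

Step 8. Diarylation, aerobic oxidation of the 2-aryl enolate, or slow or O-selective reaction with CH2I2 can spoil the one-pot sequence. The fallback sets out from 10 and 14 and comes back at 17, and it changes how the one-carbon unit is attached. The α-arylation is run with K3PO4 and quenched to isolate the 2-aryl ketone F3. An aldol reaction with aqueous formaldehyde (cat. Et3N, THF, rt) gives the 2-hydroxymethyl ketone F4. PPh3/I2/imidazole (toluene, 80 °C) then converts the neopentyl-type alcohol into 17.

Step 5. Intermolecular acylation at the more nucleophilic C4 position, attack of Tf2O on a MOM acetal, or reaction of the activated amide with the prenyl alkene may compete with the five-membered ring closure. The fallback sets out from 6 and comes back at 10. Magnesium-mediated ortho-formylation (MgCl2, Et3N, paraformaldehyde, MeCN, reflux) gives the salicylaldehyde F5. A Corey–Chaykovsky reaction (trimethylsulfoxonium iodide, NaH, DMSO, rt) with ring closure by the phenoxide gives the 2,3-dihydrobenzofuran-3-ol F6. Dess–Martin periodinane (NaHCO3, CH2Cl2, rt) oxidises it to 10.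

**Further compounds**
F1 | step 9 | rac-2-[2,2-dimethyl-8-(3-methylbut-2-en-1-yl)-2H-chromen-6-yl]-5,7-bis(methoxymethoxy)-8-(3-methylbut-2-en-1-yl)chroman-4-one | CC(C)=CCc1cc(C2CC(=O)c3c(OCOC)cc(OCOC)c(CC=C(C)C)c3O2)cc2c1OC(C)(C)C=C2
F2 | step 9 | (2R,4R)-2-[2,2-dimethyl-8-(3-methylbut-2-en-1-yl)-2H-chromen-6-yl]-5,7-bis(methoxymethoxy)-8-(3-methylbut-2-en-1-yl)chroman-4-ol | CC(C)=CCc1cc([C@H]2C[C@@H](O)c3c(OCOC)cc(OCOC)c(CC=C(C)C)c3O2)cc2c1OC(C)(C)C=C2
F3 | step 8 | rac-2-[2,2-dimethyl-8-(3-methylbut-2-en-1-yl)-2H-chromen-6-yl]-4,6-bis(methoxymethoxy)-7-(3-methylbut-2-en-1-yl)benzofuran-3(2H)-one | O=C1C(c2cc(CC=C(C)C)c3OC(C)(C)C=Cc3c2)Oc2c(CC=C(C)C)c(OCOC)cc(OCOC)c12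
F4 | step 8 | rac-2-[2,2-dimethyl-8-(3-methylbut-2-en-1-yl)-2H-chromen-6-yl]-2-(hydroxymethyl)-4,6-bis(methoxymethoxy)-7-(3-methylbut-2-en-1-yl)benzofuran-3(2H)-one | O=C1C(CO)(c2cc(CC=C(C)C)c3OC(C)(C)C=Cc3c2)Oc2c(CC=C(C)C)c(OCOC)cc(OCOC)c12
F5 | step 5 | 2-hydroxy-4,6-bis(methoxymethoxy)-3-(3-methylbut-2-en-1-yl)benzaldehyde | O=Cc1c(O)c(CC=C(C)C)c(OCOC)cc1OCOC
F6 | step 5 | rac-4,6-bis(methoxymethoxy)-7-(3-methylbut-2-en-1-yl)-2,3-dihydrobenzofuran-3-ol | OC1COc2c(CC=C(C)C)c(OCOC)cc(OCOC)c12
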